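**Plan**

Locants: chain C1 (alkyne CH) to C15 (ethyl CH3); the only ring is the oxocene O/C7–C13. Retrosynthetic cuts, in order: the C6 acetate; C3=C4 (enyne from a C4 aldehyde); C12–Br (from C12–OH with inversion); ethyl back to vinyl;
then the ring bond C12–C13, as a C12 aldehyde plus a (Z)-γ-alkoxyallylboronate (C13–C15 on the C7 oxygen); C10–Cl/C9–H (syn addition to a C9≡C10 alkyne); C10–C11 (ethylene oxide); C5–Cl; C9≡C10 (alkyne homologation of a lactol).
Enabling feature: the ring ether carbon C13 carries a two-carbon branch and sits next to the heteroatom-bearing C12 (a 2-vinyl-3-hydroxy cyclic ether retron), and the cis C9=C10 chloroalkene of the oxocene pre-folds the chain for eight-ring closure.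
Forward: C1–C6 of D-glucal become C9–C4 (O3 → ring oxygen on C7, O4 → C6 acetate, ring O5 → leaving group for C5–Cl, C6 → C4); the chain grows to C12, the chloroalkene is set, the allyl ether is borylated, the oxocene closes, then ethyl, bromide and side chain are adjusted.
Stereochemistry: C6 and C7 from D-glucal; C5 by SN2 chloride; C12/C13 by the chair allylboration (Z enol ether → OH cis to vinyl; C7 controls the face), C12 then inverted by bromide; C9=C10 by directed syn-hydrozirconation; C3=C4 (Z) by Peterson olefination.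

Key step: step 9

Remark: D-glucal is taken as the commercial starting material; "silinane" means the 2,2-di-tert-butyl-1,3,2-dioxasilinane spanning O4 and O6 (ring carbons = target C4, C5, C6), and locants in descriptive names are those of the target.

**Route**

Step 1
Reactants: 1 D-glucal; 2 di-tert-butylsilyl bis(trifluoromethanesulfonate)
Product: 3 4,6-O-(di-tert-butylsilylene)-D-glucal
Conditions: t-Bu2Si(OTf)2, pyridine, DMF, −40 °C → 0 °C
Reagents that add atoms: di-tert-butylsilyl bis(trifluoromethanesulfonate), CC(C)(C)[Si](OS(=O)(=O)C(F)(F)F)(OS(=O)(=O)C(F)(F)F)C(C)(C)C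
Why: Cyclic silylene formation is selective for the 4,6-diol (six-membered dioxasilinane), leaving only the allylic 3-OH free.

Step 2
Reactants: 3 4,6-O-(di-tert-butylsilylene)-D-glucal; 4 allyl bromide
Product: 5 3-O-allyl-4,6-O-(di-tert-butylsilylene)-D-glucal
Conditions: NaH, allyl bromide, n-Bu4NI (cat.), THF/DMF, 0 °C → rt
Reagents that add atoms: allyl bromide, C=CCBr
Why: Williamson etherification of the single free hydroxyl installs the three carbons that become C13–C15.

Step 3
Reactants: 5 3-O-allyl-4,6-O-(di-tert-butylsilylene)-D-glucal; 6 water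
Product: 7 3-O-allyl-2-deoxy-4,6-O-(di-tert-butylsilylene)-D-arabino-hexopyranose
Conditions: PPh3·HBr (cat.), H2O, THF, rt
Reagents that add atoms: water, O
Why: Acid-catalysed Markovnikov hydration of the glycal enol ether through the C1 oxocarbenium ion should give the 2-deoxy hemiacetal (anomeric mixture, of no consequence) without Ferrier displacement of the 3-O-alkyl group.

Step 4
Reactants: 7 3-O-allyl-2-deoxy-4,6-O-(di-tert-butylsilylene)-D-arabino-hexopyranose; 8 dimethyl (1-diazo-2-oxopropyl)phosphonate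
Product: 9 (5R,6R,7R)-alkynol (terminal C9≡C10; free 5-OH; 7-O-allyl; 4,6-O-silylene)
Conditions: dimethyl (1-diazo-2-oxopropyl)phosphonate, K2CO3, MeOH, 0 °C → rt
Reagents that add atoms: dimethyl (1-diazo-2-oxopropyl)phosphonate, CC(=O)C(=[N+]=[N-])P(=O)(OC)OC
Why: Ohira–Bestmann (Seyferth–Gilbert) homologation of the open-chain aldehyde tautomer adds C10 as a terminal alkyne and releases the former pyranose ring oxygen as the C5 hydroxyl.

Step 5
Reactants: 9 (5R,6R,7R)-alkynol; 10 tetrabutylammonium chloride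
Product: 12 (5S,6S,7R)-5-chloro alkyne, via triflate 11 (not isolated)
Conditions: Tf2O, pyridine, CH2Cl2, −30 °C; then n-Bu4NCl, DMF, 0 °C → rt
Reagents that add atoms: tetrabutylammonium chloride, [Cl-].CCCC[N+](CCCC)(CCCC)CCCC
Why: Triflation followed by SN2 displacement with chloride inverts C5 to the configuration of the target, as in chloride displacements of carbohydrate triflates.

Step 6
Reactants: 12 (5S,6S,7R)-5-chloro alkyne; 13 ethylene oxide
Product: 15 homopropargylic alcohol (C4–C12 chain; C9≡C10; 12-OH), via lithium acetylide 14 (not isolated)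
Conditions: n-BuLi, THF, −78 °C; BF3·OEt2; ethylene oxide, −78 °C
Reagents that add atoms: ethylene oxide, C1CO1
Why: BF3-promoted opening of the epoxide by the lithium acetylide adds C11–C12 and ends in the primary hydroxyl that directs step 7, the deactivated secondary chloride between two C–O carbons being inert at −78 °C.

Step 7
Reactants: 15 homopropargylic alcohol; 16 N-chlorosuccinimide
Product: 18 (9E)-10-chloroalkene 12-alcohol (C8 and C11 cis), via alkenylzirconocene 17 (not isolated)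
Conditions: MeLi (1.0 equiv), THF, −78 °C; Cp2Zr(H)Cl (1.1 equiv), 0 °C → rt; NCS, 0 °C
Reagents that add atoms: N-chlorosuccinimide, O=C1CCC(=O)N1Cl
Why: Alkoxide-directed hydrozirconation: the lithium alkoxide binds zirconium and delivers Zr–H intramolecularly and syn across the alkyne through a five-membered oxazirconacycle (Zr on C10, H on C9), which with about one equivalent of reagent should outrun the untethered allyl alkene, and chlorodezirconation with NCS proceeds with retention.

Step 8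
Reactants: 18 (9E)-10-chloroalkene 12-alcohol; 19 2-isopropoxy-4,4,5,5-tetramethyl-1,3,2-dioxaborolane
Product: 21 (Z)-γ-alkoxyallyl pinacol boronate 12-alcohol, via dilithio species 20 (not isolated)
Conditions: n-BuLi (1.0 equiv) then sec-BuLi (1.3 equiv), THF, −78 °C; i-PrOBpin, −78 → 0 °C; aq NH4Cl
Reagents that add atoms: 2-isopropoxy-4,4,5,5-tetramethyl-1,3,2-dioxaborolane, CC(C)OB1OC(C)(C)C(C)(C)O1
Why: After the hydroxyl is deprotonated, oxygen-directed α-lithiation of the allyl ether gives the chelated (Z)-alkoxyallyl anion, which boron electrophiles capture at the γ-terminus to give the (Z)-γ-alkoxyallylboronate, the borate formed at the alkoxide being hydrolysed on work-up.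

Step 9
Reactants: 21 (Z)-γ-alkoxyallyl pinacol boronate 12-alcohol
Product: 24 (7R,12R,13R)-10-chloro-13-vinyl-oxocen-12-ol bearing the silinane at C7, via aldehyde 22 (not isolated), via borate ester 23 (not isolated)
Conditions: Dess–Martin periodinane, NaHCO3, CH2Cl2 (0.005 M), 0 °C → rt; then N(CH2CH2OH)3, aq NaHCO3
Reagents that add atoms: none
Why: Oxidation unveils the C12 aldehyde, which is attacked through a closed six-membered chair (Zimmerman–Traxler type) transition state by C13, the γ-carbon of the (Z)-γ-alkoxyallylboronate; this vinylogous α-alkoxy carbanion equivalent reverses the native acceptor polarity of the ether carbon, so two acceptor carbons (the C12 carbonyl and the α-oxy C13) are joined. The closest known reaction type is the intramolecular allylboration of ω-formyl γ-alkoxyallylboronates to 2-vinyl-3-hydroxy cyclic ethers of six to eight ring atoms. The eight-membered oxocene (O, C7–C13) closes by 8-exo-trig addition to the aldehyde, the cis C9=C10 chloroalkene in the tether removing transannular strain and holding the two ends close. The cis relation of 12-OH and 13-vinyl follows from the Z enol ether geometry, which puts the ring oxygen axial and the C11 chain equatorial in the chair; the face of C13 is set by C7, whose side chain takes the pseudo-equatorial position so that H7 and H13 end up cis. The step needs ring closure to beat intermolecular allylboration, which high dilution and the pre-folding cis alkene should secure, and it needs the β,γ-unsaturated aldehyde not to slip into conjugation, which buffered base-free oxidation and immediate intramolecular capture should secure. The extra unsaturation (vinyl), the 12-hydroxyl and boron are the helpers, removed in steps 10, 11 and on work-up.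

Step 10
Reactants: 24 (7R,12R,13R)-10-chloro-13-vinyl-oxocen-12-ol
Product: 25 (7R,12R,13R)-10-chloro-13-ethyl-oxocen-12-ol
Conditions: 2-nitrobenzenesulfonylhydrazide, Et3N, CH2Cl2, rt
Reagents that add atoms: none
Why: Diimide reduces the monosubstituted vinyl group much faster than the trisubstituted ring chloroalkene and does not cleave C–Cl bonds.

Step 11
Reactants: 25 (7R,12R,13R)-10-chloro-13-ethyl-oxocen-12-ol; 26 carbon tetrabromide
Product: 27 (7R,12S,13R)-12-bromo-10-chloro-13-ethyl-oxocene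
Conditions: CBr4, P(n-C8H17)3, toluene, 70 °C
Reagents that add atoms: carbon tetrabromide, BrC(Br)(Br)Br
Why: Appel-type bromination through the alkoxyphosphonium ion with SN2 inversion at C12 places bromine trans to the C13 ethyl group.

Step 12
Reactants: 27 (7R,12S,13R)-12-bromo-10-chloro-13-ethyl-oxocene; 28 boron trifluoride–dimethyl sulfide
Product: 29 C4 primary alcohol with O6 di-tert-butylfluorosilyl ether
Conditions: BF3·SMe2, CH2Cl2, 0 °C; aq NaHCO3
Reagents that add atoms: boron trifluoride–dimethyl sulfide, C[S+](C)[B-](F)(F)F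
Why: Regioselective Lewis acid opening of the dioxasilinane: BF3 binds the less hindered primary oxygen and fluoride passes to silicon, so C4–OH is freed while O6 stays masked as a fluorosilyl ether.

Step 13
Reactants: 29 C4 primary alcohol with O6 di-tert-butylfluorosilyl ether
Product: 30 C4 aldehyde (α-chloro; β-silyloxy)
Conditions: Dess–Martin periodinane, NaHCO3, CH2Cl2, 0 °C
Reagents that add atoms: none
Why: Buffered Dess–Martin oxidation should give the α-chloro aldehyde without epimerising C5, the β-silyloxy group being a poor leaving group for elimination.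

Step 14
Reactants: 30 C4 aldehyde; 31 1,3-bis(triisopropylsilyl)propyne
Product: 33 (3Z)-1-triisopropylsilyl enyne, via lithium alkoxide 32 (not isolated)
Conditions: 31, n-BuLi, THF, −78 °C; then 30, −78 → −20 °C
Reagents that add atoms: 1,3-bis(triisopropylsilyl)propyne, CC(C)[Si](C(C)C)(C(C)C)CC#C[Si](C(C)C)(C(C)C)C(C)C
Why: Peterson olefination with the lithiated bis-silyl propyne, whose bulky silyl groups steer the syn elimination to the (Z)-enyne, at a temperature low enough to keep C5 and both C–halogen bonds intact.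

Step 15
Reactants: 33 (3Z)-1-triisopropylsilyl enyne
Product: 34 (3Z)-enyne 6-alcohol (deacetyl target)
Conditions: n-Bu4NF, AcOH (1:1), THF, 0 °C → rt
Reagents that add atoms: none
Why: Fluoride cleaves both the alkynyl C–Si bond and the O–Si(F) bond, and the acetic acid buffer keeps the C6 oxygen protonated so that it should not close onto C5–Cl as an epoxide.

Step 16
Reactants: 34 (3Z)-enyne 6-alcohol; 35 acetic anhydride
Product: 36 target compound CNP0228902.1
Conditions: Ac2O, pyridine, DMAP (cat.), CH2Cl2, 0 °C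
Reagents that add atoms: acetic anhydride, CC(=O)OC(C)=O
Why: Nucleophile-catalysed acetylation of the only hydroxyl under mild conditions leaves the allylic chloride and the enyne untouched.

**Compound list**

1 | D-glucal (1,5-anhydro-2-deoxy-D-arabino-hex-1-enitol) | C1=CO[C@@H]([C@H]([C@@H]1O)O)CO | starting material
2 | di-tert-butylsilyl bis(trifluoromethanesulfonate) | CC(C)(C)[Si](OS(=O)(=O)C(F)(F)F)(OS(=O)(=O)C(F)(F)F)C(C)(C)C | starting material
3 | 4,6-O-(di-tert-butylsilylene)-D-glucal | C1=CO[C@@H]2CO[Si](C(C)(C)C)(C(C)(C)C)O[C@H]2[C@@H]1O | intermediate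
4 | allyl bromide | C=CCBr | starting material
5 | 3-O-allyl-4,6-O-(di-tert-butylsilylene)-D-glucal | C1=CO[C@@H]2CO[Si](C(C)(C)C)(C(C)(C)C)O[C@H]2[C@@H]1OCC=C | intermediate
6 | water | O | starting material
7 | 3-O-allyl-2-deoxy-4,6-O-(di-tert-butylsilylene)-D-arabino-hexopyranose (anomeric mixture) | C1C(O)O[C@@H]2CO[Si](C(C)(C)C)(C(C)(C)C)O[C@H]2[C@@H]1OCC=C | intermediate
8 | dimethyl (1-diazo-2-oxopropyl)phosphonate | CC(=O)C(=[N+]=[N-])P(=O)(OC)OC | starting material
9 | (4R,5R)-4-[(1R)-1-(allyloxy)but-3-yn-1-yl]-2,2-di-tert-butyl-1,3,2-dioxasilinan-5-ol | C1[C@@H](O)[C@@H](O[Si](C(C)(C)C)(C(C)(C)C)O1)[C@H](OCC=C)CC#C | intermediate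
10 | tetrabutylammonium chloride | [Cl-].CCCC[N+](CCCC)(CCCC)CCCC | starting material
11 | 5-O-trifluoromethanesulfonate of 9 | C1[C@@H](OS(=O)(=O)C(F)(F)F)[C@@H](O[Si](C(C)(C)C)(C(C)(C)C)O1)[C@H](OCC=C)CC#C | intermediate
12 | (4S,5S)-4-[(1R)-1-(allyloxy)but-3-yn-1-yl]-2,2-di-tert-butyl-5-chloro-1,3,2-dioxasilinane | C1[C@H](Cl)[C@@H](O[Si](C(C)(C)C)(C(C)(C)C)O1)[C@H](OCC=C)CC#C | intermediate
13 | ethylene oxide (oxirane) | C1CO1 | starting material
14 | lithium acetylide of 12 | C1[C@H](Cl)[C@@H](O[Si](C(C)(C)C)(C(C)(C)C)O1)[C@H](OCC=C)CC#C[Li] | intermediate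
15 | (6R)-6-(allyloxy)-6-[(4S,5S)-2,2-di-tert-butyl-5-chloro-1,3,2-dioxasilinan-4-yl]hex-3-yn-1-ol | C1[C@H](Cl)[C@@H](O[Si](C(C)(C)C)(C(C)(C)C)O1)[C@H](OCC=C)CC#CCCO | intermediate
16 | N-chlorosuccinimide | O=C1CCC(=O)N1Cl | starting material
17 | alkenylzirconocene (five-membered oxazirconacycle: Cp2Zr bound to O12 and C10, H on C9 syn to Zr) | C1[C@H](Cl)[C@@H](O[Si](C(C)(C)C)(C(C)(C)C)O1)[C@H](OCC=C)C/C=C2\CCO[Zr]2(C3C=CC=C3)C3C=CC=C3 | intermediate
18 | (3E,6R)-6-(allyloxy)-3-chloro-6-[(4S,5S)-2,2-di-tert-butyl-5-chloro-1,3,2-dioxasilinan-4-yl]hex-3-en-1-ol | C1[C@H](Cl)[C@@H](O[Si](C(C)(C)C)(C(C)(C)C)O1)[C@H](OCC=C)C/C=C(/Cl)CCO | intermediate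
19 | 2-isopropoxy-4,4,5,5-tetramethyl-1,3,2-dioxaborolane | CC(C)OB1OC(C)(C)C(C)(C)O1 | starting material
20 | dilithio species of 18 (lithium 12-alkoxide, allyl ether lithiated α to oxygen) | C1[C@H](Cl)[C@@H](O[Si](C(C)(C)C)(C(C)(C)C)O1)[C@H](OC([Li])C=C)C/C=C(/Cl)CCO[Li] | intermediate
21 | (3E,6R)-3-chloro-6-[(4S,5S)-2,2-di-tert-butyl-5-chloro-1,3,2-dioxasilinan-4-yl]-6-{[(1Z)-3-(4,4,5,5-tetramethyl-1,3,2-dioxaborolan-2-yl)prop-1-en-1-yl]oxy}hex-3-en-1-ol | C1[C@H](Cl)[C@@H](O[Si](C(C)(C)C)(C(C)(C)C)O1)[C@H](O/C=C\CB2OC(C)(C)C(C)(C)O2)C/C=C(/Cl)CCO | intermediate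
22 | corresponding hex-3-enal (C12 aldehyde of 21) | C1[C@H](Cl)[C@@H](O[Si](C(C)(C)C)(C(C)(C)C)O1)[C@H](O/C=C\CB2OC(C)(C)C(C)(C)O2)C/C=C(/Cl)CC=O | intermediate
23 | O12 pinacol borate ester of 24 | C1[C@H](Cl)[C@@H](O[Si](C(C)(C)C)(C(C)(C)C)O1)[C@H]2C/C=C(/Cl)C[C@@H](OB3OC(C)(C)C(C)(C)O3)[C@@H](C=C)O2 | intermediate
24 | (2R,3R,5E,8R)-5-chloro-8-[(4S,5S)-2,2-di-tert-butyl-5-chloro-1,3,2-dioxasilinan-4-yl]-2-ethenyl-3,4,7,8-tetrahydro-2H-oxocin-3-ol (12-OH cis to 13-vinyl, H7 cis to H13) | C1[C@H](Cl)[C@@H](O[Si](C(C)(C)C)(C(C)(C)C)O1)[C@H]2C/C=C(/Cl)C[C@@H](O)[C@@H](C=C)O2 | intermediate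
25 | (2R,3R,5E,8R)-5-chloro-8-[(4S,5S)-2,2-di-tert-butyl-5-chloro-1,3,2-dioxasilinan-4-yl]-2-ethyl-3,4,7,8-tetrahydro-2H-oxocin-3-ol | C1[C@H](Cl)[C@@H](O[Si](C(C)(C)C)(C(C)(C)C)O1)[C@H]2C/C=C(/Cl)C[C@@H](O)[C@@H](CC)O2 | intermediate
26 | carbon tetrabromide | BrC(Br)(Br)Br | starting material
27 | (2R,3S,5E,8R)-3-bromo-5-chloro-8-[(4S,5S)-2,2-di-tert-butyl-5-chloro-1,3,2-dioxasilinan-4-yl]-2-ethyl-3,4,7,8-tetrahydro-2H-oxocine | C1[C@H](Cl)[C@@H](O[Si](C(C)(C)C)(C(C)(C)C)O1)[C@H]2C/C=C(/Cl)C[C@H](Br)[C@@H](CC)O2 | intermediate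
28 | boron trifluoride–dimethyl sulfide | C[S+](C)[B-](F)(F)F | starting material
29 | (5S,6S)-5-chloro-6-[di-tert-butyl(fluoro)silyloxy]-C4 primary alcohol carrying the (7R,12S,13R)-12-bromo-10-chloro-13-ethyl-oxocene at C6 | OC[C@H](Cl)[C@@H](O[Si](F)(C(C)(C)C)C(C)(C)C)[C@H]1C/C=C(/Cl)C[C@H](Br)[C@@H](CC)O1 | intermediate
30 | C4 aldehyde of 29 (5R by descriptor change, same spatial arrangement) | O=C[C@H](Cl)[C@@H](O[Si](F)(C(C)(C)C)C(C)(C)C)[C@H]1C/C=C(/Cl)C[C@H](Br)[C@@H](CC)O1 | intermediate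
31 | 1,3-bis(triisopropylsilyl)propyne | CC(C)[Si](C(C)C)(C(C)C)CC#C[Si](C(C)C)(C(C)C)C(C)C | starting material
32 | lithium β-silyl alkoxide (Peterson adduct of 30, new centres C3 and C4 unassigned) | [Li]OC(C(C#C[Si](C(C)C)(C(C)C)C(C)C)[Si](C(C)C)(C(C)C)C(C)C)[C@H](Cl)[C@@H](O[Si](F)(C(C)(C)C)C(C)(C)C)[C@H]1C/C=C(/Cl)C[C@H](Br)[C@@H](CC)O1 | intermediate
33 | (3Z,5S,6S)-1-triisopropylsilyl enyne with O6 di-tert-butylfluorosilyl ether | CC(C)[Si](C(C)C)(C(C)C)C#C/C=C\[C@H](Cl)[C@@H](O[Si](F)(C(C)(C)C)C(C)(C)C)[C@H]1C/C=C(/Cl)C[C@H](Br)[C@@H](CC)O1 | intermediate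
34 | (3Z,5S,6S,7R,12S,13R)-enyne 6-alcohol (deacetyl target) | C#C/C=C\[C@H](Cl)[C@@H](O)[C@H]1C/C=C(/Cl)C[C@H](Br)[C@@H](CC)O1 | intermediate
35 | acetic anhydride | CC(=O)OC(C)=O | starting material
36 | CNP0228902.1, (3Z,5S,6S,7R,9E,12S,13R) | C#C/C=C\[C@H](Cl)[C@@H](OC(C)=O)[C@H]1C/C=C(/Cl)C[C@H](Br)[C@@H](CC)O1 | target

**Count and risks**

Total steps: 16. Longest linear sequence: 16 steps (fully linear from 1).

Steps most likely to fail, in order of risk:

Step 9. The eight-membered closure may lose to intermolecular allylboration, the aldehyde may add to the wrong face of the enol ether relative to C7, or the β,γ-unsaturated aldehyde may drift into conjugation before it is captured. The fallback sets out from 18 and comes back at 24. The dilithio species 20 is quenched with Bu3SnCl to give the hydroxy (Z)-γ-alkoxyallylstannane F1. Dess–Martin oxidation gives the aldehyde stannane F2, which is stable without a Lewis acid and can be purified. Slow addition of it to BF3·OEt2 in CH2Cl2 at −78 °C closes the ring through an open transition state and should favour the 12,13-trans alcohol F3. Mitsunobu inversion (4-nitrobenzoic acid, PPh3, DIAD) gives the cis 4-nitrobenzoate F4, and K2CO3 in MeOH returns 24.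

Step 8. sec-BuLi may attack the chloroalkene (loss of HCl toward an allene or alkyne), or metalation of the allyl ether may be incomplete next to the lithium alkoxide. The fallback sets out from 18 and comes back at 21 without any strong base. Cross-metathesis with vinylboronic acid pinacol ester (second-generation Grubbs catalyst, CH2Cl2, 40 °C) gives the (E)-3-alkoxyprop-1-enylboronate F5. Nickel hydride-catalysed double-bond migration (NiCl2(dppb), LiBHEt3, THF) should then move the alkene into the enol ether position with Z geometry, giving 21.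

Step 7. Hydrozirconation of the allyl ether alkene may compete with the directed addition to the alkyne, or the regiochemistry may erode if excess reagent is needed. The fallback sets out from 3 and comes back at 18, keeping any second alkene out of the molecule until the chloroalkene exists. Compound 3 is etherified with 4-methoxybenzyl chloride (NaH) to the PMB ether F6. The operations of steps 3 to 7 then give the lactol F7, the alkynol F8, its triflate F9 (not isolated), the chloride F10, the lithium acetylide F11 (not isolated), the homopropargylic alcohol F12, the alkenylzirconocene F13 (not isolated) and the chloroalkene alcohol F14. Acetylation (Ac2O, pyridine) gives the acetate F15, and DDQ frees the C7 hydroxyl to give the hydroxy acetate F16. Acid-catalysed allylation with allyl 2,2,2-trichloroacetimidate (TfOH cat.) gives the allyl ether acetate F17, and K2CO3 in MeOH returns 18.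

Further compounds
F1 | step 9 | hydroxy (Z)-γ-alkoxyallylstannane (tributylstannyl analogue of 21) | C1[C@H](Cl)[C@@H](O[Si](C(C)(C)C)(C(C)(C)C)O1)[C@H](O/C=C\C[Sn](CCCC)(CCCC)CCCC)C/C=C(/Cl)CCO
F2 | step 9 | aldehyde stannane (C12 aldehyde of F1) | C1[C@H](Cl)[C@@H](O[Si](C(C)(C)C)(C(C)(C)C)O1)[C@H](O/C=C\C[Sn](CCCC)(CCCC)CCCC)C/C=C(/Cl)CC=O
F3 | step 9 | 12,13-trans alcohol (12S epimer of 24) | C1[C@H](Cl)[C@@H](O[Si](C(C)(C)C)(C(C)(C)C)O1)[C@H]2C/C=C(/Cl)C[C@H](O)[C@@H](C=C)O2
F4 | step 9 | cis 4-nitrobenzoate of 24 | C1[C@H](Cl)[C@@H](O[Si](C(C)(C)C)(C(C)(C)C)O1)[C@H]2C/C=C(/Cl)C[C@@H](OC(=O)c3ccc(cc3)[N+](=O)[O-])[C@@H](C=C)O2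
F5 | step 8 | (E)-3-alkoxyprop-1-enyl pinacol boronate (alkene isomer of 21) | C1[C@H](Cl)[C@@H](O[Si](C(C)(C)C)(C(C)(C)C)O1)[C@H](OC/C=C/B2OC(C)(C)C(C)(C)O2)C/C=C(/Cl)CCO
F6 | step 7 | 3-O-(4-methoxybenzyl)-4,6-O-(di-tert-butylsilylene)-D-glucal | C1=CO[C@@H]2CO[Si](C(C)(C)C)(C(C)(C)C)O[C@H]2[C@@H]1OCc1ccc(OC)cc1
F7 | step 7 | 2-deoxy lactol of F6 (anomeric mixture) | C1C(O)O[C@@H]2CO[Si](C(C)(C)C)(C(C)(C)C)O[C@H]2[C@@H]1OCc1ccc(OC)cc1
F8 | step 7 | PMB analogue of alkynol 9 | C1[C@@H](O)[C@@H](O[Si](C(C)(C)C)(C(C)(C)C)O1)[C@H](OCc1ccc(OC)cc1)CC#C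
F9 | step 7 | PMB analogue of triflate 11 | C1[C@@H](OS(=O)(=O)C(F)(F)F)[C@@H](O[Si](C(C)(C)C)(C(C)(C)C)O1)[C@H](OCc1ccc(OC)cc1)CC#C
F10 | step 7 | PMB analogue of chloride 12 | C1[C@H](Cl)[C@@H](O[Si](C(C)(C)C)(C(C)(C)C)O1)[C@H](OCc1ccc(OC)cc1)CC#C
F11 | step 7 | PMB analogue of lithium acetylide 14 | C1[C@H](Cl)[C@@H](O[Si](C(C)(C)C)(C(C)(C)C)O1)[C@H](OCc1ccc(OC)cc1)CC#C[Li]
F12 | step 7 | PMB analogue of homopropargylic alcohol 15 | C1[C@H](Cl)[C@@H](O[Si](C(C)(C)C)(C(C)(C)C)O1)[C@H](OCc1ccc(OC)cc1)CC#CCCO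
F13 | step 7 | PMB analogue of alkenylzirconocene 17 | C1[C@H](Cl)[C@@H](O[Si](C(C)(C)C)(C(C)(C)C)O1)[C@H](OCc1ccc(OC)cc1)C/C=C2\CCO[Zr]2(C3C=CC=C3)C3C=CC=C3
F14 | step 7 | PMB analogue of chloroalkene alcohol 18 | C1[C@H](Cl)[C@@H](O[Si](C(C)(C)C)(C(C)(C)C)O1)[C@H](OCc1ccc(OC)cc1)C/C=C(/Cl)CCO
F15 | step 7 | 12-O-acetate of F14 | C1[C@H](Cl)[C@@H](O[Si](C(C)(C)C)(C(C)(C)C)O1)[C@H](OCc1ccc(OC)cc1)C/C=C(/Cl)CCOC(C)=O
F16 | step 7 | 7-hydroxy 12-acetate | C1[C@H](Cl)[C@@H](O[Si](C(C)(C)C)(C(C)(C)C)O1)[C@H](O)C/C=C(/Cl)CCOC(C)=O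
F17 | step 7 | 12-O-acetate of 18 | C1[C@H](Cl)[C@@H](O[Si](C(C)(C)C)(C(C)(C)C)O1)[C@H](OCC=C)C/C=C(/Cl)CCOC(C)=O
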